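**Strategy.** The upper flavanone ring C is a β-aryloxy ketone: O1 sits on C2, β to the C4 carbonyl, with C3 (carrying C8'' of the naringenin unit) in between. Everything rests on opening that ring at O1–C2 to a (Z)-2'-hydroxy-α-aryl chalcone, whose α-aryl group is tri-O-benzyl-(2S)-naringenin attached through C8''. A cinchona-thiourea-catalysed 6-endo oxa-Michael addition of the ring-A phenol closes ring C, sets C2 (R) under catalyst control and, by kinetic C-protonation anti to the new C2 aryl, the less stable 2,3-cis C3 (R) centre in one operation. The chalcone is assembled convergently by hydrostannation of an ynone and Stille coupling with 8-iodonaringenin tribenzyl ether; neutral hydrogenolysis ends the route.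

Key step: step 11

Remark: upper-unit locants are unprimed and naringenin-unit locants double-primed; the upper ring of the target is 2,3-cis (2R,3R), the C3 epimer that base would turn into the trans compound, so no basic step follows the key step, and (2S)-naringenin of high enantiomeric purity is taken as the purchased chiral-pool material.

**Route**

Step 1
Reactants: 1 (2S)-naringenin
Product: 2 (2S)-5,7-bis(benzyloxy)-2-(4-benzyloxyphenyl)chroman-4-one
Conditions: BnOH, PPh3, DIAD (4.5 equiv each), THF, 0 °C → 40 °C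
Reagents that add atoms: benzyl alcohol OCc1ccccc1
Why: Mitsunobu etherification should alkylate all three phenols (the chelated 5-OH last) under neutral redox conditions without a free base, so the flavanone C2 centre, which racemises by ring opening in alkali, is kept.

Step 2
Reactants: 2 (2S)-5,7-bis(benzyloxy)-2-(4-benzyloxyphenyl)chroman-4-one
Product: 3 (2S)-5,7-bis(benzyloxy)-2-(4-benzyloxyphenyl)-8-iodochroman-4-one
Conditions: NIS (1.0 equiv), TFA (10 mol %), MeCN/CH2Cl2, 0 °C → rt
Reagents that add atoms: N-iodosuccinimide O=C1CCC(=O)N1I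
Why: Electrophilic aromatic iodination of a 5,7-dialkoxy flavanone should go to C8, which is flanked by the tied-back ring oxygen, in preference to C6 between two benzyloxy groups, and the acidic medium leaves C2 untouched.

Step 3
Reactants: 4 3,4-bis(benzyloxy)benzaldehyde
Product: 5 1,2-bis(benzyloxy)-4-ethynylbenzene
Conditions: dimethyl (1-diazo-2-oxopropyl)phosphonate, K2CO3, MeOH, rt
Reagents that add atoms: Ohira–Bestmann reagent CC(=O)C(=[N+]=[N-])P(=O)(OC)OC
Why: Ohira–Bestmann (Seyferth–Gilbert) homologation turns the aldehyde into the terminal alkyne under mild carbonate conditions, the added carbon becoming C3 of the upper unit.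

Step 4
Reactants: 6 2,4,6-trihydroxybenzaldehyde
Product: 7 2,4-bis(benzyloxy)-6-hydroxybenzaldehyde
Conditions: BnBr (2.1 equiv), K2CO3, DMF, 0 °C → rt
Reagents that add atoms: benzyl bromide BrCc1ccccc1
Why: Williamson etherification should take the para hydroxyl and one ortho hydroxyl and leave the second ortho hydroxyl, which is hydrogen-bonded to the formyl group.

Step 5
Reactants: 7 2,4-bis(benzyloxy)-6-hydroxybenzaldehyde
Product: 8 2,4-bis(benzyloxy)-6-(methoxymethoxy)benzaldehyde
Conditions: MOMCl, i-Pr2NEt, CH2Cl2, 0 °C → rt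
Reagents that add atoms: chloromethyl methyl ether COCCl
Why: Acetal (MOM) protection masks the future ring-closing phenol with a group that survives organolithium, tin hydride and palladium steps and is orthogonal to benzyl.

Step 6
Reactants: 5 1,2-bis(benzyloxy)-4-ethynylbenzene; 8 2,4-bis(benzyloxy)-6-(methoxymethoxy)benzaldehyde
Product: 10 rac-1-[2,4-bis(benzyloxy)-6-(methoxymethoxy)phenyl]-3-[3,4-bis(benzyloxy)phenyl]prop-2-yn-1-ol, via lithium acetylide 9 (not isolated)
Conditions: 5, n-BuLi, THF, −78 °C; then 8, −78 → 0 °C; aq. NH4Cl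
Reagents that add atoms: none
Why: 1,2-Addition of a lithium acetylide to the aldehyde forms the C3–C4 bond of the upper unit, the racemic carbinol centre being erased in the next step.

Step 7
Reactants: 10 rac-propargylic alcohol
Product: 11 1-[2,4-bis(benzyloxy)-6-(methoxymethoxy)phenyl]-3-[3,4-bis(benzyloxy)phenyl]prop-2-yn-1-one
Conditions: MnO2 (excess), CH2Cl2, rt
Reagents that add atoms: none
Why: MnO2 oxidation is selective for a propargylic and benzylic alcohol and should give the ynone without touching the ethers.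

Step 8
Reactants: 11 ynone
Product: 12 (E)-1-[2,4-bis(benzyloxy)-6-(methoxymethoxy)phenyl]-3-[3,4-bis(benzyloxy)phenyl]-2-(tributylstannyl)prop-2-en-1-one
Conditions: Bu3SnH (1.1 equiv, slow addition), Pd(PPh3)4 (3 mol %), THF, 0 °C
Reagents that add atoms: tributyltin hydride CCCC[SnH](CCCC)CCCC
Why: Hydrostannation of an alkynyl ketone under zerovalent palladium catalysis is a syn addition that places tin on the carbon next to the carbonyl and hydrogen on the β-carbon, which fixes the alkene geometry (carbonyl cis to the 3-aryl group).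

Step 9
Reactants: 12 (E)-α-stannyl enone; 3 (2S)-8-iodonaringenin tribenzyl ether
Product: 13 (Z)-1-[2,4-bis(benzyloxy)-6-(methoxymethoxy)phenyl]-3-[3,4-bis(benzyloxy)phenyl]-2-[(2S)-5,7-bis(benzyloxy)-2-(4-benzyloxyphenyl)-4-oxochroman-8-yl]prop-2-en-1-one
Conditions: Pd2(dba)3 (5 mol %), tri(2-furyl)phosphine (20 mol %), CuI (20 mol %), NMP, 60 °C
Reagents that add atoms: none
Why: Stille cross-coupling with retention of alkene geometry forms the C3–C8'' bond between the two halves under base-free conditions that do not enolise or open the flavanone of 3.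

Step 10
Reactants: 13 MOM-protected α-aryl chalcone
Product: 14 (Z)-1-[2,4-bis(benzyloxy)-6-hydroxyphenyl]-3-[3,4-bis(benzyloxy)phenyl]-2-[(2S)-5,7-bis(benzyloxy)-2-(4-benzyloxyphenyl)-4-oxochroman-8-yl]prop-2-en-1-one
Conditions: HCl (1.25 M in MeOH), THF, 0 °C → rt
Reagents that add atoms: none
Why: Acid-catalysed acetal exchange removes the MOM group activated by the ortho carbonyl without touching benzyl ethers, and a chelated 2'-hydroxy-6'-alkoxychalcone should resist cold dilute acid, so ring closure is held back for the catalyst-controlled step.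

Step 11
Reactants: 14 (Z)-2'-hydroxy-α-aryl chalcone
Product: 16 (2R,3R)-5,7-bis(benzyloxy)-2-[3,4-bis(benzyloxy)phenyl]-3-[(2S)-5,7-bis(benzyloxy)-2-(4-benzyloxyphenyl)-4-oxochroman-8-yl]chroman-4-one (2,3-cis), via chromen-4-ol enol 15 (not isolated)
Conditions: bifunctional N-[3,5-bis(trifluoromethyl)phenyl]thiourea derived from 9-amino-9-deoxy-epi-quinidine or 9-amino-9-deoxy-epi-quinine (15 mol %, using the pseudo-enantiomer that gives (2R,3R)-16), toluene, −20 °C; AcOH quench at −20 °C, rapid filtration through silica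
Reagents that add atoms: none
Why: The quinuclidine nitrogen of the catalyst deprotonates the chelated ring-A phenol while the thiourea hydrogen-bonds the enone carbonyl, the phenoxide adds to the β-carbon (future C2) to give the catalyst-bound enol 15, and the quinuclidinium C-protonates it to the ketone; this is the organocatalytic intramolecular oxa-Michael addition/protonation established for α-substituted 2'-hydroxychalcones. Ring C closes in the 6-endo-trig mode, helped by the 6'-benzyloxy and α-aryl groups, which twist the enone out of plane and place the phenol oxygen over the β-carbon. C2 (R) is set by the catalyst, which differentiates the two faces of the single (Z)-alkene; the remote 2''S centre makes any minor C2 epimer a separable diastereomer. C3 (R) is set by the substrate: in enol 15 the C2 aryl is pseudo-axial to avoid allylic strain with the C3 aryl, so the proton enters anti to it and the two aryl groups end up cis. The step needs kinetic control at C3, because equilibration would give the trans epimer; this is secured by the weakly basic catalyst, low temperature, the acid quench and the doubly ortho-substituted C3 aryl, which hinders re-enolisation. The benzyl ethers and the fully alkylated flavanone of the lower unit are inert to these conditions.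

Step 12
Reactants: 16 hepta-O-benzyl ether of the target
Product: 17 (2R,3R)-2-(3,4-dihydroxyphenyl)-5,7-dihydroxy-3-[(2S)-5,7-dihydroxy-2-(4-hydroxyphenyl)-4-oxochroman-8-yl]chroman-4-one (CNP0105436.1)
Conditions: H2 (1 atm), Pd/C (10 %), EtOAc/MeOH, rt; reversed-phase purification with 0.1 % HCO2H
Reagents that add atoms: none
Why: Hydrogenolysis of the seven benzyl ethers over palladium on carbon is neutral, so the base-labile cis C3 centre and both C2 centres should be preserved while all phenols are released.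

**Compound list**

1 | (2S)-naringenin, (2S)-5,7-dihydroxy-2-(4-hydroxyphenyl)chroman-4-one | O=C1C[C@@H](c2ccc(O)cc2)Oc2cc(O)cc(O)c21 | starting material
2 | (2S)-5,7-bis(benzyloxy)-2-(4-benzyloxyphenyl)chroman-4-one | O=C1C[C@@H](c2ccc(OCc3ccccc3)cc2)Oc2cc(OCc3ccccc3)cc(OCc3ccccc3)c21 | intermediate
3 | (2S)-5,7-bis(benzyloxy)-2-(4-benzyloxyphenyl)-8-iodochroman-4-one | O=C1C[C@@H](c2ccc(OCc3ccccc3)cc2)Oc2c(I)c(OCc3ccccc3)cc(OCc3ccccc3)c21 | intermediate
4 | 3,4-bis(benzyloxy)benzaldehyde | O=Cc1ccc(OCc2ccccc2)c(OCc2ccccc2)c1 | starting material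
5 | 1,2-bis(benzyloxy)-4-ethynylbenzene | C#Cc1ccc(OCc2ccccc2)c(OCc2ccccc2)c1 | intermediate
6 | 2,4,6-trihydroxybenzaldehyde | O=Cc1c(O)cc(O)cc1O | starting material
7 | 2,4-bis(benzyloxy)-6-hydroxybenzaldehyde | O=Cc1c(O)cc(OCc2ccccc2)cc1OCc1ccccc1 | intermediate
8 | 2,4-bis(benzyloxy)-6-(methoxymethoxy)benzaldehyde | O=Cc1c(OCOC)cc(OCc2ccccc2)cc1OCc1ccccc1 | intermediate
9 | lithium acetylide of 5, [3,4-bis(benzyloxy)phenyl]ethynyllithium | [Li]C#Cc1ccc(OCc2ccccc2)c(OCc2ccccc2)c1 | intermediate (not isolated)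
10 | rac-1-[2,4-bis(benzyloxy)-6-(methoxymethoxy)phenyl]-3-[3,4-bis(benzyloxy)phenyl]prop-2-yn-1-ol | OC(C#Cc1ccc(OCc2ccccc2)c(OCc2ccccc2)c1)c1c(OCOC)cc(OCc2ccccc2)cc1OCc1ccccc1 | intermediate
11 | 1-[2,4-bis(benzyloxy)-6-(methoxymethoxy)phenyl]-3-[3,4-bis(benzyloxy)phenyl]prop-2-yn-1-one | O=C(C#Cc1ccc(OCc2ccccc2)c(OCc2ccccc2)c1)c1c(OCOC)cc(OCc2ccccc2)cc1OCc1ccccc1 | intermediate
12 | (E)-1-[2,4-bis(benzyloxy)-6-(methoxymethoxy)phenyl]-3-[3,4-bis(benzyloxy)phenyl]-2-(tributylstannyl)prop-2-en-1-one (carbonyl cis to the 3-aryl group) | O=C(c1c(OCOC)cc(OCc2ccccc2)cc1OCc1ccccc1)/C(=C\c1ccc(OCc2ccccc2)c(OCc2ccccc2)c1)[Sn](CCCC)(CCCC)CCCC | intermediate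
13 | (Z)-1-[2,4-bis(benzyloxy)-6-(methoxymethoxy)phenyl]-3-[3,4-bis(benzyloxy)phenyl]-2-[(2S)-5,7-bis(benzyloxy)-2-(4-benzyloxyphenyl)-4-oxochroman-8-yl]prop-2-en-1-one | O=C(c1c(OCOC)cc(OCc2ccccc2)cc1OCc1ccccc1)/C(=C\c1ccc(OCc2ccccc2)c(OCc2ccccc2)c1)c1c(OCc2ccccc2)cc(OCc2ccccc2)c2c1O[C@H](c1ccc(OCc3ccccc3)cc1)CC2=O | intermediate
14 | (Z)-1-[2,4-bis(benzyloxy)-6-hydroxyphenyl]-3-[3,4-bis(benzyloxy)phenyl]-2-[(2S)-5,7-bis(benzyloxy)-2-(4-benzyloxyphenyl)-4-oxochroman-8-yl]prop-2-en-1-one | O=C(c1c(O)cc(OCc2ccccc2)cc1OCc1ccccc1)/C(=C\c1ccc(OCc2ccccc2)c(OCc2ccccc2)c1)c1c(OCc2ccccc2)cc(OCc2ccccc2)c2c1O[C@H](c1ccc(OCc3ccccc3)cc1)CC2=O | intermediate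
15 | enol tautomer of 16, a 4-hydroxy-2H-chromene with a C3=C4 double bond (C2 arranged as in 16; formally 2S by CIP because C3 is sp2) | O=C1C[C@@H](c2ccc(OCc3ccccc3)cc2)Oc2c1c(OCc1ccccc1)cc(OCc1ccccc1)c2C1=C(O)c2c(OCc3ccccc3)cc(OCc3ccccc3)cc2O[C@H]1c1ccc(OCc2ccccc2)c(OCc2ccccc2)c1 | intermediate (not isolated)
16 | (2R,3R)-5,7-bis(benzyloxy)-2-[3,4-bis(benzyloxy)phenyl]-3-[(2S)-5,7-bis(benzyloxy)-2-(4-benzyloxyphenyl)-4-oxochroman-8-yl]chroman-4-one (2,3-cis) | O=C1C[C@@H](c2ccc(OCc3ccccc3)cc2)Oc2c1c(OCc1ccccc1)cc(OCc1ccccc1)c2[C@H]1C(=O)c2c(OCc3ccccc3)cc(OCc3ccccc3)cc2O[C@H]1c1ccc(OCc2ccccc2)c(OCc2ccccc2)c1 | intermediate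
17 | (2R,3R)-2-(3,4-dihydroxyphenyl)-5,7-dihydroxy-3-[(2S)-5,7-dihydroxy-2-(4-hydroxyphenyl)-4-oxochroman-8-yl]chroman-4-one | O=C1C[C@@H](c2ccc(O)cc2)Oc2c1c(O)cc(O)c2[C@H]1C(=O)c2c(O)cc(O)cc2O[C@H]1c1ccc(O)c(O)c1 | target

**Step count.** Total: 12 steps. Longest linear sequence: 9 steps (6 → 7 → 8 → 10 → 11 → 12 → 13 → 14 → 16 → 17, steps 4 to 12).

**Steps most likely to fail**

1. Step 11. The kinetic 2,3-cis relationship may be eroded by amine-mediated enolisation at C3 during or after ring closure, and facial control at C2 may be incomplete on this hindered α-aryl chalcone. The fallback separates the two stereochemical tasks. It sets out from 14, which is cyclised with the same catalyst in toluene at room temperature for a prolonged time so that C3 equilibrates. This should give the 2,3-trans compound (2R,3S)-5,7-bis(benzyloxy)-2-[3,4-bis(benzyloxy)phenyl]-3-[(2S)-5,7-bis(benzyloxy)-2-(4-benzyloxyphenyl)-4-oxochroman-8-yl]chroman-4-one F1; any C2 epimer is a diastereomer because of the 2''S centre and is removed by chromatography. Soft enolisation of F1 (TMSOTf, Et3N, CH2Cl2, −78 → 0 °C) should give the bis(trimethylsilyl enol ether) of both chromanone rings F2. Low-temperature protonolysis of F2 (Et3N·3HF, THF, −78 °C) protonates C3 anti to the C2 aryl in a separate, base-free operation and returns to the route at 16.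

2. Step 9. Transmetalation of the α-stannyl enone onto a doubly ortho-substituted, electron-rich arylpalladium centre may be slow, so that protodestannylation and homocoupling overtake the coupling. The fallback reverses the polarity of the union. From 12, iododestannylation (I2, CH2Cl2, 0 °C) with retention should give (E)-1-[2,4-bis(benzyloxy)-6-(methoxymethoxy)phenyl]-3-[3,4-bis(benzyloxy)phenyl]-2-iodoprop-2-en-1-one F3. From 3, Miyaura borylation (B2pin2, PdCl2(dppf), KOAc, dioxane, 80 °C) should give (2S)-5,7-bis(benzyloxy)-2-(4-benzyloxyphenyl)-8-(4,4,5,5-tetramethyl-1,3,2-dioxaborolan-2-yl)chroman-4-one F4. Suzuki–Miyaura coupling of F3 with F4 (Pd(OAc)2, SPhos, K3PO4, toluene/H2O, 40 °C) comes back to the route at 13.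

3. Step 12. During the long sevenfold debenzylation, hydrogenolytic opening of the benzylic C2–O1 and C2''–O1'' bonds and surface-mediated epimerisation at C3 may compete. The fallback replaces reduction by Lewis-acid dealkylation. It sets out from 16, which is treated with BCl3 and pentamethylbenzene as cation scavenger in CH2Cl2 at −78 °C and quenched cold with MeOH. It arrives directly at 17 without any new compound (none, F0).

**Further compounds**

F1 | step 11 | (2R,3S)-5,7-bis(benzyloxy)-2-[3,4-bis(benzyloxy)phenyl]-3-[(2S)-5,7-bis(benzyloxy)-2-(4-benzyloxyphenyl)-4-oxochroman-8-yl]chroman-4-one (2,3-trans epimer of 16) | O=C1C[C@@H](c2ccc(OCc3ccccc3)cc2)Oc2c1c(OCc1ccccc1)cc(OCc1ccccc1)c2[C@@H]1C(=O)c2c(OCc3ccccc3)cc(OCc3ccccc3)cc2O[C@H]1c1ccc(OCc2ccccc2)c(OCc2ccccc2)c1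
F2 | step 11 | bis(trimethylsilyl enol ether) of F1, with C3=C4 and C3''=C4'' double bonds and both C4 oxygens silylated (C2 and C2'' arranged as in 16) | C[Si](C)(C)OC1=C[C@@H](c2ccc(OCc3ccccc3)cc2)Oc2c1c(OCc1ccccc1)cc(OCc1ccccc1)c2C1=C(O[Si](C)(C)C)c2c(OCc3ccccc3)cc(OCc3ccccc3)cc2O[C@H]1c1ccc(OCc2ccccc2)c(OCc2ccccc2)c1
F3 | step 9 | (E)-1-[2,4-bis(benzyloxy)-6-(methoxymethoxy)phenyl]-3-[3,4-bis(benzyloxy)phenyl]-2-iodoprop-2-en-1-one | O=C(c1c(OCOC)cc(OCc2ccccc2)cc1OCc1ccccc1)/C(I)=C\c1ccc(OCc2ccccc2)c(OCc2ccccc2)c1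
F4 | step 9 | (2S)-5,7-bis(benzyloxy)-2-(4-benzyloxyphenyl)-8-(4,4,5,5-tetramethyl-1,3,2-dioxaborolan-2-yl)chroman-4-one | O=C1C[C@@H](c2ccc(OCc3ccccc3)cc2)Oc2c(B3OC(C)(C)C(C)(C)O3)c(OCc3ccccc3)cc(OCc3ccccc3)c21
F0 | step 12 | none | none
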